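**Retrosynthetic overview**

1. The target is (5S,9R,10S,13S)-labd-7-ene-15,17-diyl diacetate; C17 and the C7=C8 bond are traced back to a C8 ketone (enol triflate, methoxycarbonylation, reduction), i.e. a 17-nor-8-ketone.
2. The strategy rests on this feature: the gem-dimethyl carbon C4 is bonded to the ring-fusion methine C5, which sits beside the methyl-bearing quaternary C10 and is γ to C8 through ring B. With ring B as a C8 silyl dienol ether (C8=C7–C6=C5), a tertiary C4 cation on the C10 arm can close ring A by forming C4–C5.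
3. Ring B comes from 3-methylcyclohexenone: catalytic asymmetric conjugate addition of the homoprenyl Grignard sets C10, and the enolate is relayed to C9 alkylation with the C11–C16 iodide (C13 from methyl hydrogen (R)-3-methylglutarate).
4. C5 and C9 are not controlled kinetically; both are enolisable in the Δ6-en-8-one and are set by equilibration after ring closure.
5. Ring order: ring B (purchased), then ring A (step 10).

Key step: step 10

**Remarks on the chemistry**

- Labdane numbering is used throughout (C17 on C8, C18/C19 on C4, C20 on C10, C16 on C13).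
- The ligand enantiomer in step 5 is the one that gives the (R) enol ether 10; the sense is to be assigned on the derived ketone in a pilot run. Any minor C10 antipode becomes a diastereomer after step 6 and is to be removed at 18.
- Compounds 12–16 are carried as a pair of C9 epimers and are drawn as the epimer that maps onto the target. Compound 17 is a set of C5/C9 epimers. All converge in step 11.

**Route**

Step 1
Reactants: 1 methyl hydrogen (R)-3-methylglutarate
Product: 2 methyl (R)-5-hydroxy-3-methylpentanoate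
Conditions: BH3·SMe2 (1.1 equiv), THF, −10 °C → rt; MeOH quench
Reagents that add atoms: none
Why: Chemoselective borane reduction of a carboxylic acid beside an ester (the acid is activated as an acyloxyborane, the ester is not reduced at this temperature); the stereocentre is not involved, and 2 is silylated at once to forestall lactonisation.

Step 2
Reactants: 2 methyl (R)-5-hydroxy-3-methylpentanoate
Product: 3 methyl (R)-5-[(tert-butyldiphenylsilyl)oxy]-3-methylpentanoate
Conditions: TBDPSCl, imidazole, CH2Cl2, 0 °C → rt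
Reagents that add atoms: tert-butyl(chloro)diphenylsilane, CC(C)(C)[Si](Cl)(c1ccccc1)c1ccccc1
Why: Imidazole-promoted silylation of a primary alcohol; the bulky TBDPS ether is chosen because it should tolerate anhydrous HCl, TiCl4 and the basic steps that follow.

Step 3
Reactants: 3 methyl (R)-5-[(tert-butyldiphenylsilyl)oxy]-3-methylpentanoate
Product: 4 (S)-5-[(tert-butyldiphenylsilyl)oxy]-3-methylpentan-1-ol
Conditions: i-Bu2AlH (2.5 equiv), CH2Cl2, −78 → 0 °C; aq. potassium sodium tartrate
Reagents that add atoms: none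
Why: Hydride reduction of the ester to the primary alcohol leaves the silyl ether intact, so the two glutarate arms are now differentiated (the descriptor changes to S only through CIP ranking).

Step 4
Reactants: 4 (S)-5-[(tert-butyldiphenylsilyl)oxy]-3-methylpentan-1-ol
Product: 5 (R)-tert-butyl[(5-iodo-3-methylpentyl)oxy]diphenylsilane
Conditions: I2, PPh3, imidazole, CH2Cl2, 0 °C → rt
Reagents that add atoms: iodine, II
Why: Appel-type iodination, SN2 displacement of the oxyphosphonium by iodide at the primary carbon; the remote stereocentre (future C13) is untouched.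

Step 5
Reactants: 6 5-bromo-2-methylpent-2-ene; 7 3-methylcyclohex-2-en-1-one
Product: 10 (R)-trimethyl{[3-methyl-3-(4-methylpent-3-en-1-yl)cyclohex-1-en-1-yl]oxy}silane, via (4-methylpent-3-en-1-yl)magnesium bromide 8 (not isolated), via bromomagnesium enolate 9 (not isolated)
Conditions: Mg, Et2O, reflux; then 7, Cu(OTf)2 (3 mol %), C2-symmetric chiral imidazolinium tetrafluoroborate (NHC precursor, 4 mol %), Et2O, 0 °C; then TMSCl, Et3N, HMPA, 0 °C → rt
Reagents that add atoms: chlorotrimethylsilane, C[Si](C)(C)Cl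
Why: Copper–carbene-catalysed asymmetric conjugate addition of a Grignard reagent to a β,β-disubstituted enone builds the quaternary centre (future C10), whose configuration is set by the face selection of the chiral carbene–copper complex, and O-silylation of the magnesium enolate stores the enolate position at C8–C9.

Step 6
Reactants: 10 (R)-trimethyl{[3-methyl-3-(4-methylpent-3-en-1-yl)cyclohex-1-en-1-yl]oxy}silane; 5 (R)-tert-butyl[(5-iodo-3-methylpentyl)oxy]diphenylsilane
Product: 12 (2RS,3R)-2-{(3S)-5-[(tert-butyldiphenylsilyl)oxy]-3-methylpentyl}-3-methyl-3-(4-methylpent-3-en-1-yl)cyclohexan-1-one, via lithium enolate 11 (not isolated)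
Conditions: MeLi (1.0 equiv), THF, 0 °C → rt; then 5 (1.3 equiv), HMPA, −78 °C → rt
Reagents that add atoms: none
Why: Regiospecific lithium enolate generation from the silyl enol ether followed by SN2 C-alkylation with the primary iodide forms C9–C11; the new C9 centre forms without control (epimer pair) and is set in step 11, while C10 and C13 are spectators.

Step 7
Reactants: 12 (2RS,3R)-2-{(3S)-5-[(tert-butyldiphenylsilyl)oxy]-3-methylpentyl}-3-methyl-3-(4-methylpent-3-en-1-yl)cyclohexan-1-one
Product: 14 (5S,6RS)-6-{(3S)-5-[(tert-butyldiphenylsilyl)oxy]-3-methylpentyl}-5-methyl-5-(4-methylpent-3-en-1-yl)cyclohex-2-en-1-one, via kinetic trimethylsilyl enol ether 13 (not isolated)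
Conditions: LiN(i-Pr)2, THF, −78 °C; TMSCl; then crude, Pd(OAc)2 (10 mol %), O2 (1 atm), DMSO, rt
Reagents that add atoms: none
Why: Saegusa–Ito oxidation: kinetic deprotonation takes the C7 methylene and not the hindered C9 methine, and the oxa-π-allylpalladium intermediate loses a β-hydride from C6 to give the Δ6 enone, while O2 returns zerovalent palladium to divalent palladium.

Step 8
Reactants: 14 (5S,6RS)-6-{(3S)-5-[(tert-butyldiphenylsilyl)oxy]-3-methylpentyl}-5-methyl-5-(4-methylpent-3-en-1-yl)cyclohex-2-en-1-one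
Product: 15 (5S,6RS)-6-{(3S)-5-[(tert-butyldiphenylsilyl)oxy]-3-methylpentyl}-5-(4-chloro-4-methylpentyl)-5-methylcyclohex-2-en-1-one
Conditions: HCl (anhydrous gas), CH2Cl2, −78 → −30 °C; cold aq. NaHCO3
Reagents that add atoms: hydrogen chloride, Cl
Why: Ionic Markovnikov hydrochlorination of the trisubstituted alkene through the tertiary carbocation gives the tertiary chloride; the electron-poor enone alkene and the TBDPS ether should not react at low temperature, and any β-chloro ketone from reversible HCl addition to the enone reverts with base in the work-up or in step 9.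

Step 9
Reactants: 15 (5S,6RS)-6-{(3S)-5-[(tert-butyldiphenylsilyl)oxy]-3-methylpentyl}-5-(4-chloro-4-methylpentyl)-5-methylcyclohex-2-en-1-one
Product: 16 tert-butyl{[(3S)-5-{(1RS,6S)-2-[(tert-butyldimethylsilyl)oxy]-6-(4-chloro-4-methylpentyl)-6-methylcyclohexa-2,4-dien-1-yl}-3-methylpentyl]oxy}diphenylsilane (C8 silyl dienol ether, C8=C7–C6=C5)
Conditions: TBSOTf (1.2 equiv), Et3N (2.0 equiv), CH2Cl2, −78 → 0 °C
Reagents that add atoms: tert-butyldimethylsilyl trifluoromethanesulfonate, CC(C)(C)[Si](C)(C)OS(=O)(=O)C(F)(F)F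
Why: Soft enolisation (vinylogous silyl enol ether formation): O-silylation gives a silyloxyallyl cation from which Et3N should remove a γ-proton at the C5 methylene in preference to the α′ C9–H, a methine shielded by quaternary C10 and its own side chain, giving the through-conjugated 1-silyloxy-1,3-diene; no stereocentre is formed or touched.

Step 10
Reactants: 16 tert-butyl{[(3S)-5-{(1RS,6S)-2-[(tert-butyldimethylsilyl)oxy]-6-(4-chloro-4-methylpentyl)-6-methylcyclohexa-2,4-dien-1-yl}-3-methylpentyl]oxy}diphenylsilane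
Product: 17 15-[(tert-butyldiphenylsilyl)oxy]-17-norlabd-6-en-8-one (10S,13S; set of C5/C9 epimers)
Conditions: TiCl4 (1.1 equiv), 2,6-di-tert-butyl-4-methylpyridine (0.3 equiv), CH2Cl2 (0.01 M), −78 °C; aq. NaHCO3
Reagents that add atoms: none
Why: TiCl4 abstracts chloride from the tertiary C4–Cl bond (SN1) and the C4 cation is captured by C5, the γ-carbon of the C8 silyl dienol ether; the O-silyl oxocarbenium ion so formed loses its silyl group to chloride and releases the conjugated Δ6-en-8-one. The closest known reactions are the Lewis-acid α-tert-alkylation of silyl enol ethers by tertiary chlorides, the γ-selective (vinylogous Mukaiyama-type) alkylation of silyl dienol ethers and enol-ether-terminated cation–olefin cyclisations. Ring A closes as a six-membered ring through the C10–C1–C2–C3 tether, with the attacking C5=C6 bond exocyclic to the new ring (6-enol-exo type) and the free C4 cation as electrophile. C5 is the one new stereocentre: a chair-like closure lets C4 reach only the C5 face anti to the C10 methyl, so the cis ring fusion is the expected kinetic result; this is not relied upon, because C5 stays vinylogously enolisable and is set in step 11. The step needs γ (C5) over α (C7) attack and ring closure over E1 loss of HCl: the tether secures the first, since C7 could only be reached through a bridged ring and the linear dienol ether has no nucleophilic C9. Low temperature, high dilution and the hindered pyridine, which traps stray HCl before it cleaves the dienol ether, serve the second.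

Step 11
Reactants: 17 15-[(tert-butyldiphenylsilyl)oxy]-17-norlabd-6-en-8-one (set of C5/C9 epimers)
Product: 18 (5S,9R,10S,13S)-15-[(tert-butyldiphenylsilyl)oxy]-17-norlabd-6-en-8-one
Conditions: t-BuOK (0.3 equiv), t-BuOH–THF (1:1), rt, argon; aq. NH4Cl
Reagents that add atoms: none
Why: Base-mediated thermodynamic epimerisation: reversible γ-deprotonation at C5 (extended dienolate) and α′-deprotonation at C9 let both centres settle relative to the fixed C10, expected to give the trans ring fusion with the equatorial C9 side chain, because each cis-fused conformer keeps a 1,3-diaxial contact to the axial C4 methyl and adds the gauche interactions of a cis-decalin.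

Step 12
Reactants: 18 (5S,9R,10S,13S)-15-[(tert-butyldiphenylsilyl)oxy]-17-norlabd-6-en-8-one
Product: 19 (5S,9R,10S,13S)-15-[(tert-butyldiphenylsilyl)oxy]-17-norlabdan-8-one
Conditions: H2 (1 atm), 10% Pd/C, EtOAc, rt
Reagents that add atoms: none
Why: Heterogeneous catalytic hydrogenation of the disubstituted conjugated alkene under neutral conditions; no stereocentre is formed and C5 and C9 cannot epimerise.

Step 13
Reactants: 19 (5S,9R,10S,13S)-15-[(tert-butyldiphenylsilyl)oxy]-17-norlabdan-8-one
Product: 21 (5S,9R,10S,13S)-15-[(tert-butyldiphenylsilyl)oxy]-17-norlabd-7-en-8-yl trifluoromethanesulfonate, via potassium enolate 20 (not isolated)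
Conditions: KN(SiMe3)2 (1.2 equiv), THF, −78 °C; PhNTf2, −78 → 0 °C
Reagents that add atoms: N-phenylbis(trifluoromethanesulfonimide), O=S(=O)(N(c1ccccc1)S(=O)(=O)C(F)(F)F)C(F)(F)F
Why: Kinetic enolisation with a hindered amide base takes a C7 methylene proton (C9–H is a methine flanked by quaternary C10), and O-triflation fixes the double bond at C7–C8 (regioselective enol triflate formation).

Step 14
Reactants: 21 (5S,9R,10S,13S)-15-[(tert-butyldiphenylsilyl)oxy]-17-norlabd-7-en-8-yl trifluoromethanesulfonate
Product: 22 methyl (5S,9R,10S,13S)-15-[(tert-butyldiphenylsilyl)oxy]labd-7-en-17-oate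
Conditions: Pd(OAc)2 (5 mol %), PPh3 (10 mol %), CO (1 atm), Et3N, MeOH–DMF, 60 °C
Reagents that add atoms: carbon monoxide, [C-]#[O+]; methanol, CO
Why: Palladium-catalysed methoxycarbonylation of an enol triflate (oxidative addition to zerovalent palladium, CO insertion, methanolysis of the acylpalladium) attaches C17 to C8 and keeps the double bond at C7–C8.

Step 15
Reactants: 22 methyl (5S,9R,10S,13S)-15-[(tert-butyldiphenylsilyl)oxy]labd-7-en-17-oate
Product: 23 (5S,9R,10S,13S)-15-[(tert-butyldiphenylsilyl)oxy]labd-7-en-17-ol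
Conditions: i-Bu2AlH (2.5 equiv), CH2Cl2, −78 → 0 °C; aq. potassium sodium tartrate
Reagents that add atoms: none
Why: 1,2-Reduction of the α,β-unsaturated ester to the allylic alcohol; the trisubstituted alkene and the silyl ether are not affected.

Step 16
Reactants: 23 (5S,9R,10S,13S)-15-[(tert-butyldiphenylsilyl)oxy]labd-7-en-17-ol
Product: 24 (5S,9R,10S,13S)-labd-7-ene-15,17-diol
Conditions: Bu4NF, THF, rt
Reagents that add atoms: none
Why: Fluoride-induced desilylation, driven by Si–F bond formation, frees the C15 alcohol.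

Step 17
Reactants: 24 (5S,9R,10S,13S)-labd-7-ene-15,17-diol
Product: 25 (5S,9R,10S,13S)-labd-7-ene-15,17-diyl diacetate
Conditions: Ac2O, pyridine, DMAP (cat.), CH2Cl2, rt
Reagents that add atoms: acetic anhydride, CC(=O)OC(C)=O
Why: DMAP-catalysed acylation of both primary alcohols gives the diacetate; no stereocentre is affected.

**Compound list**

1 | methyl hydrogen (R)-3-methylglutarate | C[C@H](CC(=O)O)CC(=O)OC | starting material
2 | methyl (R)-5-hydroxy-3-methylpentanoate | C[C@H](CCO)CC(=O)OC | intermediate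
3 | methyl (R)-5-[(tert-butyldiphenylsilyl)oxy]-3-methylpentanoate | C[C@H](CCO[Si](c1ccccc1)(c1ccccc1)C(C)(C)C)CC(=O)OC | intermediate
4 | (S)-5-[(tert-butyldiphenylsilyl)oxy]-3-methylpentan-1-ol | C[C@H](CCO[Si](c1ccccc1)(c1ccccc1)C(C)(C)C)CCO | intermediate
5 | (R)-tert-butyl[(5-iodo-3-methylpentyl)oxy]diphenylsilane | C[C@H](CCO[Si](c1ccccc1)(c1ccccc1)C(C)(C)C)CCI | intermediate
6 | 5-bromo-2-methylpent-2-ene | CC(C)=CCCBr | starting material
7 | 3-methylcyclohex-2-en-1-one | CC1=CC(=O)CCC1 | starting material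
8 | (4-methylpent-3-en-1-yl)magnesium bromide | CC(C)=CCC[Mg]Br | intermediate
9 | bromomagnesium (R)-3-methyl-3-(4-methylpent-3-en-1-yl)cyclohex-1-en-1-olate | Br[Mg]OC1=C[C@@](C)(CCC=C(C)C)CCC1 | intermediate
10 | (R)-trimethyl{[3-methyl-3-(4-methylpent-3-en-1-yl)cyclohex-1-en-1-yl]oxy}silane | C[Si](C)(C)OC1=C[C@@](C)(CCC=C(C)C)CCC1 | intermediate
11 | lithium (R)-3-methyl-3-(4-methylpent-3-en-1-yl)cyclohex-1-en-1-olate | [Li]OC1=C[C@@](C)(CCC=C(C)C)CCC1 | intermediate
12 | (2RS,3R)-2-{(3S)-5-[(tert-butyldiphenylsilyl)oxy]-3-methylpentyl}-3-methyl-3-(4-methylpent-3-en-1-yl)cyclohexan-1-one (C9 epimer pair, drawn 2R) | CC(C)(C)[Si](c1ccccc1)(c1ccccc1)OCC[C@@H](C)CC[C@H]2C(=O)CCC[C@]2(C)CCC=C(C)C | intermediate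
13 | kinetic trimethylsilyl enol ether of 12 (double bond C7=C8; C9 epimer pair) | CC(C)(C)[Si](c1ccccc1)(c1ccccc1)OCC[C@@H](C)CC[C@H]2C(O[Si](C)(C)C)=CCC[C@]2(C)CCC=C(C)C | intermediate
14 | (5S,6RS)-6-{(3S)-5-[(tert-butyldiphenylsilyl)oxy]-3-methylpentyl}-5-methyl-5-(4-methylpent-3-en-1-yl)cyclohex-2-en-1-one (drawn 6R) | CC(C)(C)[Si](c1ccccc1)(c1ccccc1)OCC[C@@H](C)CC[C@H]2C(=O)C=CC[C@]2(C)CCC=C(C)C | intermediate
15 | (5S,6RS)-6-{(3S)-5-[(tert-butyldiphenylsilyl)oxy]-3-methylpentyl}-5-(4-chloro-4-methylpentyl)-5-methylcyclohex-2-en-1-one (drawn 6R) | CC(C)(C)[Si](c1ccccc1)(c1ccccc1)OCC[C@@H](C)CC[C@H]2C(=O)C=CC[C@]2(C)CCCC(C)(C)Cl | intermediate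
16 | tert-butyl{[(3S)-5-{(1RS,6S)-2-[(tert-butyldimethylsilyl)oxy]-6-(4-chloro-4-methylpentyl)-6-methylcyclohexa-2,4-dien-1-yl}-3-methylpentyl]oxy}diphenylsilane (key-step precursor, drawn 1R) | CC(C)(C)[Si](c1ccccc1)(c1ccccc1)OCC[C@@H](C)CC[C@H]2C(O[Si](C)(C)C(C)(C)C)=CC=C[C@]2(C)CCCC(C)(C)Cl | intermediate
17 | 15-[(tert-butyldiphenylsilyl)oxy]-17-norlabd-6-en-8-one, 10S,13S, set of C5/C9 epimers | CC(C)(C)[Si](c1ccccc1)(c1ccccc1)OCC[C@@H](C)CCC1C(=O)C=CC2C(C)(C)CCC[C@]12C | intermediate
18 | (5S,9R,10S,13S)-15-[(tert-butyldiphenylsilyl)oxy]-17-norlabd-6-en-8-one (trans-fused) | CC(C)(C)[Si](c1ccccc1)(c1ccccc1)OCC[C@@H](C)CC[C@H]1C(=O)C=C[C@H]2C(C)(C)CCC[C@]12C | intermediate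
19 | (5S,9R,10S,13S)-15-[(tert-butyldiphenylsilyl)oxy]-17-norlabdan-8-one | CC(C)(C)[Si](c1ccccc1)(c1ccccc1)OCC[C@@H](C)CC[C@H]1C(=O)CC[C@H]2C(C)(C)CCC[C@]12C | intermediate
20 | potassium Δ7-enolate of 19 | CC(C)(C)[Si](c1ccccc1)(c1ccccc1)OCC[C@@H](C)CC[C@H]1C(O[K])=CC[C@H]2C(C)(C)CCC[C@]12C | intermediate
21 | (5S,9R,10S,13S)-15-[(tert-butyldiphenylsilyl)oxy]-17-norlabd-7-en-8-yl trifluoromethanesulfonate | CC(C)(C)[Si](c1ccccc1)(c1ccccc1)OCC[C@@H](C)CC[C@H]1C(OS(=O)(=O)C(F)(F)F)=CC[C@H]2C(C)(C)CCC[C@]12C | intermediate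
22 | methyl (5S,9R,10S,13S)-15-[(tert-butyldiphenylsilyl)oxy]labd-7-en-17-oate | CC(C)(C)[Si](c1ccccc1)(c1ccccc1)OCC[C@@H](C)CC[C@H]1C(C(=O)OC)=CC[C@H]2C(C)(C)CCC[C@]12C | intermediate
23 | (5S,9R,10S,13S)-15-[(tert-butyldiphenylsilyl)oxy]labd-7-en-17-ol | CC(C)(C)[Si](c1ccccc1)(c1ccccc1)OCC[C@@H](C)CC[C@H]1C(CO)=CC[C@H]2C(C)(C)CCC[C@]12C | intermediate
24 | (5S,9R,10S,13S)-labd-7-ene-15,17-diol | OCC[C@@H](C)CC[C@H]1C(CO)=CC[C@H]2C(C)(C)CCC[C@]12C | intermediate
25 | (5S,9R,10S,13S)-labd-7-ene-15,17-diyl diacetate | CC(=O)OCC[C@@H](C)CC[C@H]1C(COC(C)=O)=CC[C@H]2C(C)(C)CCC[C@]12C | target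

**Step count**

Total step count: 17. Longest linear sequence: 16 steps (steps 1–4, then steps 6–17, from 1); the ring-B branch (step 5) joins at step 6.

**Steps most likely to fail**

Step 10 (ring-A closure). After ionisation, the C4 cation may lose a proton (E1) faster than it is captured, and the HCl released may cleave the dienol ether before cyclisation, returning open-chain enones. The fallback changes the initiating group to an epoxide, which is opened by the Lewis acid without release of HCl. It sets out from 14: epoxidation of the trisubstituted alkene (mCPBA, NaHCO3, CH2Cl2, 0 °C) gives the 3,4-epoxy enone F1. Silylation as in step 9 (TBSOTf, Et3N, −78 °C) gives the epoxy silyl dienol ether F2. MeAlCl2 (CH2Cl2, −78 °C) opens the epoxide at its tertiary carbon C4 with capture by C5, an epoxide-initiated cyclisation terminated by a silyl enol ether, to give the 3-hydroxy-17-norlabd-6-en-8-one F3. Barton–McCombie deoxygenation through the 3-O-(imidazol-1-ylthiocarbonyl) derivative F4 (1,1′-thiocarbonyldiimidazole, DMAP, 60 °C; then Bu3SnH, AIBN, toluene, 100 °C) comes back to the route at 17.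

Step 6 (C9 alkylation). SN2 attack by the enolate carbon next to quaternary C10 may be slow enough for proton transfer between product and enolate to compete, leading to alkylation at C7, dialkylation or O-alkylation. The fallback replaces the SN2 step by an aldol addition and sets out from 4 and 10. Oxidation of 4 (Dess–Martin periodinane, CH2Cl2) gives (R)-5-[(tert-butyldiphenylsilyl)oxy]-3-methylpentanal F5. Mukaiyama aldol addition of 10 to F5 (BF3·OEt2, CH2Cl2, −78 °C) gives the β-hydroxy ketone F6. Mesylation (MsCl, Et3N) gives the mesylate F7, and elimination with DBU gives the exocyclic C9=C11 enone F8. Conjugate reduction with [(Ph3P)CuH]6 (toluene, rt), which leaves the isolated trisubstituted alkene alone, comes back to the route at 12.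

Step 9 (dienol ether formation). Deprotonation may occur in part at C9 and give the cross-conjugated 2-silyloxy diene, which would close a ring through C9 instead of C5. The fallback makes the wanted proton doubly activated and sets out from 14. Treatment with t-BuOK (t-BuOH–THF) gives the extended dienolate, and kinetic protonation at C7 (AcOH, −78 °C) gives the deconjugated β,γ-enone F9 (double bond C5=C6). Hydrochlorination as in step 8 gives the tertiary chloride F10. TBSOTf/Et3N then removes the C7 proton, which is both allylic and α to the ketone, and comes back to the route at 16.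

**Further compounds**

F1 | step 10 | 3,4-epoxide of 14: 6-{(3S)-5-[(tert-butyldiphenylsilyl)oxy]-3-methylpentyl}-5-[3-(3,3-dimethyloxiran-2-yl)propyl]-5-methylcyclohex-2-en-1-one | CC(C)(C)[Si](c1ccccc1)(c1ccccc1)OCC[C@@H](C)CC[C@H]2C(=O)C=CC[C@]2(C)CCC3OC3(C)C
F2 | step 10 | C8 tert-butyldimethylsilyl dienol ether of F1 | CC(C)(C)[Si](c1ccccc1)(c1ccccc1)OCC[C@@H](C)CC[C@H]2C(O[Si](C)(C)C(C)(C)C)=CC=C[C@]2(C)CCC3OC3(C)C
F3 | step 10 | 15-[(tert-butyldiphenylsilyl)oxy]-3-hydroxy-17-norlabd-6-en-8-one (C3/C5/C9 epimers) | CC(C)(C)[Si](c1ccccc1)(c1ccccc1)OCC[C@@H](C)CCC1C(=O)C=CC2C(C)(C)C(O)CC[C@]12C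
F4 | step 10 | 3-O-(imidazol-1-ylthiocarbonyl) derivative of F3 | CC(C)(C)[Si](c1ccccc1)(c1ccccc1)OCC[C@@H](C)CCC1C(=O)C=CC2C(C)(C)C(OC(=S)n3ccnc3)CC[C@]12C
F5 | step 6 | (R)-5-[(tert-butyldiphenylsilyl)oxy]-3-methylpentanal | C[C@H](CCO[Si](c1ccccc1)(c1ccccc1)C(C)(C)C)CC=O
F6 | step 6 | C11-hydroxy aldol adduct (β-hydroxy ketone) | CC(C)(C)[Si](c1ccccc1)(c1ccccc1)OCC[C@@H](C)CC(O)C2C(=O)CCC[C@]2(C)CCC=C(C)C
F7 | step 6 | methanesulfonate of F6 | CC(C)(C)[Si](c1ccccc1)(c1ccccc1)OCC[C@@H](C)CC(OS(C)(=O)=O)C2C(=O)CCC[C@]2(C)CCC=C(C)C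
F8 | step 6 | exocyclic C9=C11 enone | CC(C)(C)[Si](c1ccccc1)(c1ccccc1)OCC[C@@H](C)CC=C2C(=O)CCC[C@]2(C)CCC=C(C)C
F9 | step 9 | β,γ-enone: 2-{(3S)-5-[(tert-butyldiphenylsilyl)oxy]-3-methylpentyl}-3-methyl-3-(4-methylpent-3-en-1-yl)cyclohex-4-en-1-one | CC(C)(C)[Si](c1ccccc1)(c1ccccc1)OCC[C@@H](C)CCC2C(=O)CC=C[C@]2(C)CCC=C(C)C
F10 | step 9 | tertiary chloride of F9 | CC(C)(C)[Si](c1ccccc1)(c1ccccc1)OCC[C@@H](C)CCC2C(=O)CC=C[C@]2(C)CCCC(C)(C)Cl
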